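**Early times.** In its first 25.0 min the alpha run lost 8.00 % of its electrophile; the new flask has the same charges but half the free base, and runs to 10 h.

- alpha: electrophile 20 mM; nucleophile 24 mM; free base 120 mM; protic impurity 4 mM; run made earlier
- flask: electrophile 20 mM; nucleophile 24.0 mM; free base 60.0 mM; protic impurity 4.00 mM; time 10 h

alpha run (percent of the electrophile charged)

| time / min | electrophile / % | target / % |
|---|---|---|
| 25.0 | 92 | 8 |
| 50.0 | 87 | 14 |
| 80.0 | 81 | 18 |
| 90.0 | 79 | 18 |
| 120 | 77 | 27 |

(standard deviation of a reading: 1.5 percentage points)

- the earlier runs were read with a standard deviation of 1.5 percentage points
- the earlier runs do not show how much of nucleophile is bound; that part of a forecast is a guess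
- no earlier run changes the charge of free base; that part of a forecast is a guess

- part of the electrophile that has reacted at 10 h
- share of free nucleophile in free nucleophile and protonated nucleophile together, at 10 h

**Closed form.** Take electrophile and nucleophile to react pair by pair. The nucleophile excess matches the impurity charge, so if the impurity takes that excess, the two stay equal. The second-order rate then integrates simply: the reciprocal of the electrophile fraction climbs linearly with time. A line from the start through the last reading has slope 0.149 /h, which gives 59.9 % reacted at 10 h.

**Free base.** The flask's free base exceeds its electrophile charge, so the acid has room on it, and the slope is carried over unchanged. This is a guess, since no earlier run varies the base.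

**Weak link.** The first reading lies above that line, with 0.209 /h from the start. The slope between the second and last readings is therefore safer: 0.128 /h, the reciprocal clock, the rise of the reciprocal fraction per hour. Run on from the last reading, it gives 56.9 % reacted. If each electrophile reacted frees one acid, and base and the remaining nucleophile bind it equally, the free share is about 83.4 %, again a guess.

**Forecast.** The forecast gave 58 % and 80 %, with “a wide range because the base effect is unmeasured”.

**Result.** The flask reaches 55.1 % reacted and a free share of 94.7 %, above the guess. Counted from the last alpha reading, which carries its scatter, to the flask's result, the reciprocal rises 0.116 /h, against the clock's 0.128 /h.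

    nucleophile + acid set free ⇌ protonated nucleophile, settled at all times (K = 840 /M)
    electrophile + acid set free → side product (k = 1.00 /M/h)
    electrophile + nucleophile → acid set free + target (k = 8.70 /M/h)
    nucleophile + protic impurity → quenched reagent (k = 13.0 /M/h)
    acid set free + free base ⇌ salt of the base (K = 9700 /M, k = 200 /M/h)
    nucleophile ⇌ dormant form (K = 0.770, k = 0.140 /h)

**Dormant form.** By their own step alone, nucleophile and dormant form relax with a half-life of 2.15 h, short against 10 h, and the last alpha reading falls inside it. At 10.0 h the flask holds 21.2 % of the nucleophile charge as nucleophile beside 20.1 % as dormant form. Carried to 100 h, the clock gives 92.8 % reacted, and the flask left that long reaches 91.1 %.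

The earlier runs and the new flask were computed on assumed constants; noise was put on by code.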